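**Plan**

1. Ring numbering used here: C1 = CH carrying the C7 oxymethylene arm, C2 = methyl-bearing alkene carbon, C3 = alkene CH, C4 = CH2, C5 = acyloxy CH, C6 = CMe2. The retrosynthesis first cuts the aryl ether at C7–O and the ester at O5, moves the C2=C3 alkene out to an exocyclic methylidene and takes C5 back to a ketone.
2. In that 4-methylidenecyclohexanone the atoms O5, C5, C4, C3, C2 and the exocyclic carbon on C2 (the later methyl) are the γ,δ-unsaturated carbonyl array of a Claisen product. C3–C4 is therefore cut, and the carbocycle is traced to a 2,5-dimethylideneoxane whose ring oxygen O5 sits on the later methyl carbon.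
3. The oxane is the methylenated δ-lactone of an acyclic hydroxy ester. Its chain is cut at C1–C6 (Mukaiyama–Michael addition), at the methylidene on C2 (Mannich methylenation) and at C1=C2 (Wittig).
4. Forward: the chain is joined in that reverse order, the lactone ring is closed at O5–C5 and methylenated, and the oxane is transposed into the carbocycle (the only ring-forming C–C event). C5 reduction, acylation, alkene migration, desilylation and etherification follow.
5. Stereochemistry: C1 is set by catalyst control in the Mukaiyama–Michael step and passes through the rearrangement untouched. C5 is set by hydride delivery anti to the C7 arm (cis). The acyl stereocentre comes from (R)-2-methylbutanoic acid.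

Key step: step 6

Remark: TBS = tert-butyldimethylsilyl; the enantiomer of the IDPi catalyst that shields the correct face in step 2 would be identified by a test reaction.

**Route**

Step 1
Reactants: 1 (tert-butyldimethylsilyloxy)acetaldehyde; 2 methyl (triphenylphosphoranylidene)acetate
Product: 3 methyl (E)-4-[(tert-butyldimethylsilyl)oxy]but-2-enoate
Conditions: CH2Cl2, rt
Reagents that add atoms: none
Why: Wittig olefination of an unhindered aldehyde with a stabilised ylide should give the (E)-enoate; no stereocentre is formed.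

Step 2
Reactants: 3 methyl (E)-4-[(tert-butyldimethylsilyl)oxy]but-2-enoate; 4 1-methoxy-2-methyl-1-(trimethylsilyloxy)prop-1-ene
Product: 6 dimethyl (3S)-3-{[(tert-butyldimethylsilyl)oxy]methyl}-2,2-dimethylpentanedioate, via silyl ketene acetal adduct 5 (not isolated)
Conditions: IDPi precatalyst (N,N′-bis(triflyl) imidodiphosphorimidate of 3,3′-bis[3,5-bis(trifluoromethyl)phenyl]-BINOL, 2 mol%, enantiomer chosen for (3S)-6), 4 (1.5 equiv), toluene, −40 °C; aq. NaHCO3 work-up
Reagents that add atoms: none
Why: In this silylium-catalysed asymmetric Mukaiyama–Michael addition to an α,β-unsaturated methyl ester, the chiral counter-anion should leave only the Re face of C3 of the O-silylated enoate open to the ketene acetal, which sets the 3S centre (later ring carbon C1) next to the gem-dimethyl carbon, and work-up hydrolyses adduct 5 to the diester.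

Step 3
Reactants: 6 dimethyl (3S)-3-{[(tert-butyldimethylsilyl)oxy]methyl}-2,2-dimethylpentanedioate
Product: 10 dimethyl (3R)-3-{[(tert-butyldimethylsilyl)oxy]methyl}-2,2-dimethyl-4-methylidenepentanedioate, via lithium enolate 7 (not isolated), via Mannich base 8 (not isolated), via ammonium iodide 9 (not isolated)
Conditions: LiN(i-Pr)2, THF, −78 °C; CH2=NMe2+ I−, −78 °C to rt; MeI, MeOH, rt; aq. NaHCO3/CH2Cl2
Reagents that add atoms: Eschenmoser's salt (N,N-dimethylmethylideneammonium iodide), C=[N+](C)C.[I-]
Why: Only the CH2 ester can be enolised (the other is α-quaternary), so one enolate should undergo Mannich alkylation, and N-methylation followed by mild-base E1cB loss of trimethylamine installs the α-methylidene without touching the neighbouring stereocentre (the descriptor changes by priority only).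

Step 4
Reactants: 10 dimethyl (3R)-3-{[(tert-butyldimethylsilyl)oxy]methyl}-2,2-dimethyl-4-methylidenepentanedioate
Product: 12 (4S)-4-{[(tert-butyldimethylsilyl)oxy]methyl}-3,3-dimethyl-5-methylideneoxan-2-one, via hydroxy ester 11 (not isolated)
Conditions: i-Bu2AlH (2.1 equiv), CH2Cl2, −78 °C; aq. potassium sodium tartrate (KNaC4H4O6); then PPTS (cat.), toluene, 60 °C
Reagents that add atoms: none
Why: Chemoselective hydride reduction should take the unhindered conjugated ester to the allylic alcohol much faster than the neopentyl-type ester, and acid-catalysed lactonisation onto that ester then closes the δ-lactone with gem-dimethyl assistance.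

Step 5
Reactants: 12 (4S)-4-{[(tert-butyldimethylsilyl)oxy]methyl}-3,3-dimethyl-5-methylideneoxan-2-one
Product: 13 (4S)-4-{[(tert-butyldimethylsilyl)oxy]methyl}-3,3-dimethyl-2,5-dimethylideneoxane
Conditions: Cp2TiMe2 (2.5 equiv), toluene, 70 °C, dark; filtration through Et3N-deactivated basic Al2O3
Reagents that add atoms: dimethyltitanocene Cp2TiMe2, C[Ti](C)(C1C=CC=C1)C1C=CC=C1
Why: In this Petasis methylenation, Cp2Ti=CH2 formed on heating should convert the lactone carbonyl into the exocyclic enol ether through an oxatitanacyclobutane under non-acidic conditions, and the enol ether cannot migrate into the ring because the adjacent carbon is quaternary.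

Step 6
Reactants: 13 (4S)-4-{[(tert-butyldimethylsilyl)oxy]methyl}-3,3-dimethyl-2,5-dimethylideneoxane
Product: 14 (3S)-3-{[(tert-butyldimethylsilyl)oxy]methyl}-2,2-dimethyl-4-methylidenecyclohexan-1-one
Conditions: Me2AlCl (1.5 equiv), CH2Cl2, −78 to 0 °C; aq. NaHCO3
Reagents that add atoms: none
Why: Proposed new method: Me2AlCl should bind the enol-ether oxygen and loosen the allylic O–CH2 bond, so that the exocyclic vinyl carbon bonds to an allyl terminus either in a charge-accelerated boat [3,3] shift through a bicyclo[2.2.2]-like array or, in the ionised limit, by collapse of a tethered aluminium enolate and 2-alkylallyl cation. The closest known reactions are aluminium-promoted Claisen rearrangements of 2-methylidene-oxanes made by lactone methylenation and Petasis–Ferrier-type 1,3 oxygen-to-carbon shifts of cyclic enol ethers. The cyclohexanone closes as the oxane opens, formally a 6-(enolendo)-exo-tet attack of the enolate carbon on the allyl unit (6-endo in the SN2′ sense), and the two senses give the same product because both allyl termini are CH2 groups. No stereocentre is created, and the existing one keeps its configuration because none of its bonds is broken. The step needs chemoselectivity only: the enol ether cannot tautomerise (quaternary neighbour), the allyl cation has no β-hydrogen to lose, O-recombination merely regenerates 13, and the alkylaluminium scavenges protons that would hydrolyse the enol ether.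

Step 7
Reactants: 14 (3S)-3-{[(tert-butyldimethylsilyl)oxy]methyl}-2,2-dimethyl-4-methylidenecyclohexan-1-one
Product: 15 (1R,3S)-3-{[(tert-butyldimethylsilyl)oxy]methyl}-2,2-dimethyl-4-methylidenecyclohexan-1-ol
Conditions: NaBH4, MeOH, 0 °C
Reagents that add atoms: none
Why: In this borohydride reduction of a 2,2-dimethylcyclohexanone, the small hydride should add to the carbonyl face remote from the silyloxymethyl arm (axial delivery on the chair with that arm equatorial), giving the equatorial 1R alcohol cis to the arm.

Step 8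
Reactants: 15 (1R,3S)-3-{[(tert-butyldimethylsilyl)oxy]methyl}-2,2-dimethyl-4-methylidenecyclohexan-1-ol; 16 (R)-2-methylbutanoic acid
Product: 17 (1R,3S)-3-{[(tert-butyldimethylsilyl)oxy]methyl}-2,2-dimethyl-4-methylidenecyclohexyl (2R)-2-methylbutanoate
Conditions: DCC, DMAP, CH2Cl2, 0 °C to rt
Reagents that add atoms: none
Why: Steglich esterification (carbodiimide activation with DMAP acyl transfer) should acylate the hindered secondary alcohol with retention at the carbinol carbon, and the unactivated α-alkyl stereocentre of the acid is not expected to epimerise.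

Step 9
Reactants: 17 (1R,3S)-3-{[(tert-butyldimethylsilyl)oxy]methyl}-2,2-dimethyl-4-methylidenecyclohexyl (2R)-2-methylbutanoate
Product: 18 (1R,5S)-5-{[(tert-butyldimethylsilyl)oxy]methyl}-4,6,6-trimethylcyclohex-3-en-1-yl (2R)-2-methylbutanoate
Conditions: chloro[N,N′-bis(3,5-di-tert-butylsalicylidene)-1,2-cyclohexanediaminato]cobalt (trivalent cobalt, 3 mol%), PhSiH3 (6 mol%), benzene, rt
Reagents that add atoms: none
Why: In this cobalt-hydride hydrogen-atom-transfer isomerisation, reversible H-atom addition to the 1,1-disubstituted alkene gives a tertiary radical, and hydrogen abstraction from the open ring CH2 (not from the congested methine beside the quaternary carbon) should give the endocyclic trisubstituted alkene, which is inert to further transfer, so the ring stereocentres are kept.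

Step 10
Reactants: 18 (1R,5S)-5-{[(tert-butyldimethylsilyl)oxy]methyl}-4,6,6-trimethylcyclohex-3-en-1-yl (2R)-2-methylbutanoate
Product: 19 (1R,5S)-5-(hydroxymethyl)-4,6,6-trimethylcyclohex-3-en-1-yl (2R)-2-methylbutanoate
Conditions: Bu4NF, AcOH, THF, 0 °C to rt
Reagents that add atoms: none
Why: Fluoride-mediated desilylation, buffered with acetic acid, should free the primary alcohol without acyl migration or ester cleavage.

Step 11
Reactants: 19 (1R,5S)-5-(hydroxymethyl)-4,6,6-trimethylcyclohex-3-en-1-yl (2R)-2-methylbutanoate; 20 umbelliferone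
Product: 21 (1R,5S)-4,6,6-trimethyl-5-{[(2-oxo-2H-chromen-7-yl)oxy]methyl}cyclohex-3-en-1-yl (2R)-2-methylbutanoate
Conditions: PPh3, DIAD, THF, 0 °C to rt
Reagents that add atoms: none
Why: In this Mitsunobu etherification the acidic phenol (pKa about 8) should displace the alkoxyphosphonium of the primary alcohol by SN2 at CH2, so no stereocentre is involved.

**Compound list**

1 | (tert-butyldimethylsilyloxy)acetaldehyde | CC(C)(C)[Si](C)(C)OCC=O | starting material
2 | methyl (triphenylphosphoranylidene)acetate | COC(=O)C=P(c1ccccc1)(c1ccccc1)c1ccccc1 | starting material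
3 | methyl (E)-4-[(tert-butyldimethylsilyl)oxy]but-2-enoate | COC(=O)/C=C/CO[Si](C)(C)C(C)(C)C | intermediate
4 | 1-methoxy-2-methyl-1-(trimethylsilyloxy)prop-1-ene (methyl trimethylsilyl dimethylketene acetal) | COC(O[Si](C)(C)C)=C(C)C | starting material
5 | methyl (3S)-3-{[(tert-butyldimethylsilyl)oxy]methyl}-5-methoxy-2,2-dimethyl-5-(trimethylsilyloxy)pent-4-enoate | COC(=O)C(C)(C)[C@@H](CO[Si](C)(C)C(C)(C)C)C=C(OC)O[Si](C)(C)C | intermediate
6 | dimethyl (3S)-3-{[(tert-butyldimethylsilyl)oxy]methyl}-2,2-dimethylpentanedioate | COC(=O)C[C@H](CO[Si](C)(C)C(C)(C)C)C(C)(C)C(=O)OC | intermediate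
7 | lithium enolate of 6 at C4 (3S) | [Li+].COC([O-])=C[C@H](CO[Si](C)(C)C(C)(C)C)C(C)(C)C(=O)OC | intermediate
8 | dimethyl (3S)-3-{[(tert-butyldimethylsilyl)oxy]methyl}-4-[(dimethylamino)methyl]-2,2-dimethylpentanedioate (C4 epimers) | COC(=O)C(CN(C)C)[C@H](CO[Si](C)(C)C(C)(C)C)C(C)(C)C(=O)OC | intermediate
9 | N-methyl quaternary ammonium iodide of 8 (3S) | COC(=O)C(C[N+](C)(C)C)[C@H](CO[Si](C)(C)C(C)(C)C)C(C)(C)C(=O)OC.[I-] | intermediate
10 | dimethyl (3R)-3-{[(tert-butyldimethylsilyl)oxy]methyl}-2,2-dimethyl-4-methylidenepentanedioate | COC(=O)C(=C)[C@H](CO[Si](C)(C)C(C)(C)C)C(C)(C)C(=O)OC | intermediate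
11 | methyl (3S)-3-{[(tert-butyldimethylsilyl)oxy]methyl}-4-(hydroxymethyl)-2,2-dimethylpent-4-enoate | COC(=O)C(C)(C)[C@@H](CO[Si](C)(C)C(C)(C)C)C(=C)CO | intermediate
12 | (4S)-4-{[(tert-butyldimethylsilyl)oxy]methyl}-3,3-dimethyl-5-methylideneoxan-2-one | O=C1OCC(=C)[C@H](CO[Si](C)(C)C(C)(C)C)C1(C)C | intermediate
13 | (4S)-4-{[(tert-butyldimethylsilyl)oxy]methyl}-3,3-dimethyl-2,5-dimethylideneoxane | C=C1OCC(=C)[C@H](CO[Si](C)(C)C(C)(C)C)C1(C)C | intermediate
14 | (3S)-3-{[(tert-butyldimethylsilyl)oxy]methyl}-2,2-dimethyl-4-methylidenecyclohexan-1-one | O=C1CCC(=C)[C@H](CO[Si](C)(C)C(C)(C)C)C1(C)C | intermediate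
15 | (1R,3S)-3-{[(tert-butyldimethylsilyl)oxy]methyl}-2,2-dimethyl-4-methylidenecyclohexan-1-ol | O[C@@H]1CCC(=C)[C@H](CO[Si](C)(C)C(C)(C)C)C1(C)C | intermediate
16 | (R)-2-methylbutanoic acid | CC[C@@H](C)C(=O)O | starting material
17 | (1R,3S)-3-{[(tert-butyldimethylsilyl)oxy]methyl}-2,2-dimethyl-4-methylidenecyclohexyl (2R)-2-methylbutanoate | CC[C@@H](C)C(=O)O[C@@H]1CCC(=C)[C@H](CO[Si](C)(C)C(C)(C)C)C1(C)C | intermediate
18 | (1R,5S)-5-{[(tert-butyldimethylsilyl)oxy]methyl}-4,6,6-trimethylcyclohex-3-en-1-yl (2R)-2-methylbutanoate | CC[C@@H](C)C(=O)O[C@@H]1CC=C(C)[C@H](CO[Si](C)(C)C(C)(C)C)C1(C)C | intermediate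
19 | (1R,5S)-5-(hydroxymethyl)-4,6,6-trimethylcyclohex-3-en-1-yl (2R)-2-methylbutanoate | CC[C@@H](C)C(=O)O[C@@H]1CC=C(C)[C@H](CO)C1(C)C | intermediate
20 | umbelliferone (7-hydroxy-2H-chromen-2-one) | Oc1ccc2ccc(=O)oc2c1 | starting material
21 | (1R,5S)-4,6,6-trimethyl-5-{[(2-oxo-2H-chromen-7-yl)oxy]methyl}cyclohex-3-en-1-yl (2R)-2-methylbutanoate | CC[C@@H](C)C(=O)O[C@@H]1CC=C(C)[C@H](COc2ccc3ccc(=O)oc3c2)C1(C)C | target

**Step count**

Total steps: 11. Longest linear sequence: 11 steps (from 1).

**Steps most likely to fail**

Step 6. The oxygen-to-carbon allyl shift may be too slow through the constrained boat geometry, so that Lewis-acid-induced protonation or oligomerisation of the enol ether, or migration of the exocyclic alkenes, wins. The fallback sets out from lactone 12 and returns at ketone 14, making the same C3–C4 bond stepwise by known reactions. MeLi (THF, −78 °C) would open the lactone to (4S)-4-{[(tert-butyldimethylsilyl)oxy]methyl}-5-(hydroxymethyl)-3,3-dimethylhex-5-en-2-one F1, which equilibrates with its lactol. CBr4/PPh3 would act on the open form to give (4R)-5-(bromomethyl)-4-{[(tert-butyldimethylsilyl)oxy]methyl}-3,3-dimethylhex-5-en-2-one F2. LiN(i-Pr)2 (THF, −78 to 0 °C) would then form the only possible enolate (methyl side), which closes the ring by intramolecular allylic alkylation to 14; any O-alkylation would only give 13.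

Step 9. Hydrogen abstraction may occur at the ring methine instead of the ring CH2, which moves the alkene to the tetrasubstituted position and erases the C1 stereocentre, or the isomerisation may stall. The fallback sets out from 17 and returns at 18, fixing the alkene position by regioselective enolisation. Ozonolysis (O3, CH2Cl2/MeOH, −78 °C; Me2S) would give (1R,3S)-3-{[(tert-butyldimethylsilyl)oxy]methyl}-2,2-dimethyl-4-oxocyclohexyl (2R)-2-methylbutanoate F3. Kinetic deprotonation at the unhindered CH2 with LiN(SiMe3)2 and trapping with PhNTf2 (THF, −78 °C) would give (1R,5S)-5-{[(tert-butyldimethylsilyl)oxy]methyl}-6,6-dimethyl-4-(trifluoromethylsulfonyloxy)cyclohex-3-en-1-yl (2R)-2-methylbutanoate F4. Coupling with Me2CuLi (THF, −20 °C) would then deliver 18.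

Step 2. Facial discrimination or turnover may be poor because the γ-silyloxy group is not a simple alkyl or aryl substituent, or silyl transfer to the ether oxygen may interfere. The fallback sets out from enoate 3 and returns at hydroxy ester 11 (which lactonises to 12 as in step 4); it forms the C1–C2 bond asymmetrically instead of C1–C6.
- Rhodium-catalysed 1,4-addition of isopropenylboronic acid pinacol ester ([Rh(cod)Cl]2, monovalent rhodium, (S)-BINAP, KOH, dioxane/H2O, 50 °C) is expected by the usual 2-si-face model to deliver the alkenyl group to the Si face of C3 and give methyl (3R)-3-{[(tert-butyldimethylsilyl)oxy]methyl}-4-methylpent-4-enoate F5.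
- Two successive enolate methylations (LiN(i-Pr)2, MeI, THF, −78 °C) would lead through methyl (3R)-3-{[(tert-butyldimethylsilyl)oxy]methyl}-2,4-dimethylpent-4-enoate F6 to methyl (3S)-3-{[(tert-butyldimethylsilyl)oxy]methyl}-2,2,4-trimethylpent-4-enoate F7.
- Allylic hydroxylation of the isopropenyl methyl group (SeO2 cat., t-BuOOH, CH2Cl2) would give 11.

**Further compounds**

F1 | step 6 | (4S)-4-{[(tert-butyldimethylsilyl)oxy]methyl}-5-(hydroxymethyl)-3,3-dimethylhex-5-en-2-one | CC(=O)C(C)(C)[C@@H](CO[Si](C)(C)C(C)(C)C)C(=C)CO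
F2 | step 6 | (4R)-5-(bromomethyl)-4-{[(tert-butyldimethylsilyl)oxy]methyl}-3,3-dimethylhex-5-en-2-one | CC(=O)C(C)(C)[C@@H](CO[Si](C)(C)C(C)(C)C)C(=C)CBr
F3 | step 9 | (1R,3S)-3-{[(tert-butyldimethylsilyl)oxy]methyl}-2,2-dimethyl-4-oxocyclohexyl (2R)-2-methylbutanoate | CC[C@@H](C)C(=O)O[C@@H]1CCC(=O)[C@H](CO[Si](C)(C)C(C)(C)C)C1(C)C
F4 | step 9 | (1R,5S)-5-{[(tert-butyldimethylsilyl)oxy]methyl}-6,6-dimethyl-4-(trifluoromethylsulfonyloxy)cyclohex-3-en-1-yl (2R)-2-methylbutanoate | CC[C@@H](C)C(=O)O[C@@H]1CC=C(OS(=O)(=O)C(F)(F)F)[C@H](CO[Si](C)(C)C(C)(C)C)C1(C)C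
F5 | step 2 | methyl (3R)-3-{[(tert-butyldimethylsilyl)oxy]methyl}-4-methylpent-4-enoate | COC(=O)C[C@@H](CO[Si](C)(C)C(C)(C)C)C(C)=C
F6 | step 2 | methyl (3R)-3-{[(tert-butyldimethylsilyl)oxy]methyl}-2,4-dimethylpent-4-enoate (C2 epimers) | COC(=O)C(C)[C@@H](CO[Si](C)(C)C(C)(C)C)C(C)=C
F7 | step 2 | methyl (3S)-3-{[(tert-butyldimethylsilyl)oxy]methyl}-2,2,4-trimethylpent-4-enoate | COC(=O)C(C)(C)[C@@H](CO[Si](C)(C)C(C)(C)C)C(C)=C
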